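## Retrosynthetic overview

1. The aryl ether is made last, by Mitsunobu coupling of umbelliferone with the (E)-allylic alcohol; the (E)-trisubstituted alkene comes from a terminal alkyne by Zr-catalysed methylalumination and hydroxymethylation.
2. Enabling feature of the core (6-oxabicyclo[3.2.1]octane; carbocycle C1–C2–C3–C4–C5–C8, oxolane C1–C7–O6–C5–C8): quaternary C1 carries CH3 and the oxymethylene C7 next to the carbinol C2, and O6 ties C7 to C5, which is 1,3-diaxial to C1. With C7 at the aldehyde level, the C2(OH)–C1–C7H=O array is the product pattern of a semipinacol shift.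
3. Key disconnection: bond C1–C8 is moved back to C7–C8, giving a monocyclic trans-2,3-epoxycycloheptyl silyl ether (ring C7–C1–C2–C3–C4–C5–C8). Forward, ring contraction 7 → 6, lactolisation by the C5 hydroxyl and silane reduction run in one flask.
4. The cycloheptene comes from ring-closing metathesis of an acyclic diene; its C7 carbinol from a Felkin–Anh isopropenyl addition; C8 and C5 from Cu-catalysed Grignard opening of a Sharpless epoxide.
5. Order of ring formation: cycloheptene (metathesis) → oxirane on that ring → cyclohexane and oxolane together in the key step; the coumarin is brought in intact.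

Key step: step 10

Remark (convention): in the Why lines, C1–C8 and O6 are the locants of the 6-oxabicyclo[3.2.1]octane core of the target and are also used for the atoms of earlier compounds that become them; compound names carry their own IUPAC locants.

## Route

Step 1
Reactants: 1 hex-1-en-5-yne
Product: 3 (2E)-3-methylhepta-2,6-dien-1-ol, via alkenylalane 2 (not isolated)
Conditions: Me3Al, Cp2ZrCl2 (25 mol%), CH2Cl2, 0 °C to rt; then n-BuLi, (CH2O)n, THF, −78 °C to rt
Reagents that add atoms: trimethylaluminium C[Al](C)C; paraformaldehyde (as formaldehyde) C=O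
Why: Negishi zirconium-catalysed syn-methylalumination of the terminal alkyne (the unactivated terminal alkene does not compete) gives the (E)-alkenylalane 2, whose lithium ate complex is hydroxymethylated by formaldehyde with retention of the alkene geometry.

Step 2
Reactants: 3 (2E)-3-methylhepta-2,6-dien-1-ol
Product: 4 [(2S,3S)-3-(but-3-en-1-yl)-3-methyloxiran-2-yl]methanol
Conditions: Ti(OiPr)4 (5 mol%), L-(+)-diethyl tartrate (6 mol%), t-BuOOH, 4 Å MS, CH2Cl2, −20 °C
Reagents that add atoms: tert-butyl hydroperoxide CC(C)(C)OO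
Why: Katsuki–Sharpless asymmetric epoxidation: with L-(+)-tartrate an (E)-3,3-disubstituted allylic alcohol of the geraniol type gives the (2S,3S)-epoxide, which fixes the later C5 directly and C8 through the next step, and the remote terminal alkene is not touched by the titanium–tartrate system.

Step 3
Reactants: 4 [(2S,3S)-3-(but-3-en-1-yl)-3-methyloxiran-2-yl]methanol; 5 (4-bromobut-1-yn-1-yl)trimethylsilane
Product: 7 (2R,3S)-3-methyl-2-[4-(trimethylsilyl)but-3-yn-1-yl]hept-6-ene-1,3-diol, via Grignard reagent 6 (not isolated)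
Conditions: 5, Mg, THF, rt (gives 6, 3 equiv); then CuI (10 mol%), 4, THF, −40 to 0 °C
Reagents that add atoms: none
Why: Copper-catalysed Grignard opening of a 2,3-epoxy alcohol: SN2 attack with inversion occurs at the only non-quaternary oxirane carbon (the later C8), giving the 1,3-diol with C8 and the untouched tertiary C5 in the required relative and absolute sense.

Step 4
Reactants: 7 (2R,3S)-3-methyl-2-[4-(trimethylsilyl)but-3-yn-1-yl]hept-6-ene-1,3-diol
Product: 8 bis(trimethylsilyl) ether of 7
Conditions: N-(trimethylsilyl)imidazole, CH2Cl2, rt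
Reagents that add atoms: N-(trimethylsilyl)imidazole C[Si](C)(C)n1ccnc1
Why: Exhaustive silylation with a powerful silyl donor masks the tertiary hydroxyl as a non-chelating ether and turns the primary one into the substrate of the next step.

Step 5
Reactants: 8 bis(trimethylsilyl) ether of 7
Product: 9 (2S,3S)-3-methyl-2-[4-(trimethylsilyl)but-3-yn-1-yl]-3-[(trimethylsilyl)oxy]hept-6-enal
Conditions: (COCl)2, DMSO, CH2Cl2, −78 °C; then Et3N, −78 to −30 °C
Reagents that add atoms: none
Why: Swern conditions oxidise a primary trimethylsilyl ether directly to the aldehyde while the hindered tertiary silyl ether is inert, so no free β-hydroxy aldehyde prone to retro-aldol cleavage is formed, and the low temperature limits epimerisation at the α-carbon (C8).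

Step 6
Reactants: 9 (2S,3S)-3-methyl-2-[4-(trimethylsilyl)but-3-yn-1-yl]-3-[(trimethylsilyl)oxy]hept-6-enal
Product: 11 (3R,4R,5S)-2,5-dimethyl-4-[4-(trimethylsilyl)but-3-yn-1-yl]nona-1,8-diene-3,5-diol, via tertiary silyl ether carbinol 10 (not isolated)
Conditions: isopropenylmagnesium bromide, THF, −78 °C; then 1 M aq HCl, THF, 0 °C
Reagents that add atoms: isopropenylmagnesium bromide C=C(C)[Mg]Br
Why: Felkin–Anh addition of the Grignard reagent anti to the quaternary, silyloxy-bearing C5 (reinforced by 1,3-anti induction of the non-chelating β-silyloxy group) sets C7 with its oxygen anti to the side chain on the future ring, and the acidic work-up cleaves the labile tertiary trimethylsilyl ether of 10.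

Step 7
Reactants: 11 (3R,4R,5S)-2,5-dimethyl-4-[4-(trimethylsilyl)but-3-yn-1-yl]nona-1,8-diene-3,5-diol
Product: 12 (1S,2R,3R)-1,4-dimethyl-2-[4-(trimethylsilyl)but-3-yn-1-yl]cyclohept-4-ene-1,3-diol
Conditions: second-generation Grubbs catalyst (H2IMes)(PCy3)Cl2Ru=CHPh (5 mol%), CH2Cl2 (5 mM), 40 °C
Reagents that add atoms: none
Why: Ring-closing metathesis: the carbene loads on the monosubstituted alkene and closes on the 1,1-disubstituted alkene of the allylic alcohol to give the trisubstituted cycloheptene, while the silylated alkyne could only react through an eight-membered enyne closure and stays intact.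

Step 8
Reactants: 12 (1S,2R,3R)-1,4-dimethyl-2-[4-(trimethylsilyl)but-3-yn-1-yl]cyclohept-4-ene-1,3-diol
Product: 13 (1S,2R,3R)-1,4-dimethyl-3-[(triethylsilyl)oxy]-2-[4-(trimethylsilyl)but-3-yn-1-yl]cyclohept-4-en-1-ol
Conditions: Et3SiCl, imidazole, DMF, 0 °C
Reagents that add atoms: chlorotriethylsilane CC[Si](Cl)(CC)CC
Why: Chemoselective silylation of the secondary allylic hydroxyl in the presence of the tertiary one installs the activating group of the migration origin and leaves the C5 hydroxyl free as directing group and later nucleophile.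

Step 9
Reactants: 13 (1S,2R,3R)-1,4-dimethyl-3-[(triethylsilyl)oxy]-2-[4-(trimethylsilyl)but-3-yn-1-yl]cyclohept-4-en-1-ol
Product: 14 trans-epoxy silyl ether: the 4,5-epoxide of 13 with the oxirane oxygen on the ring face of the C1 hydroxyl and the C2 side chain, anti to OSiEt3
Conditions: VO(acac)2 (5 mol%), t-BuOOH (decane), CH2Cl2, 0 °C to rt
Reagents that add atoms: tert-butyl hydroperoxide CC(C)(C)OO
Why: Vanadium-catalysed hydroxyl-directed epoxidation: the only free hydroxyl, the tertiary C5–OH, binds pentavalent vanadium and passes the peroxide oxygen across the ring to the alkene face it occupies, which is also the face anti to the pseudoaxial OSiEt3, so the oxirane (later C1 and C2) is formed syn to the side chain and trans to the silyloxy group.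

Step 10
Reactants: 14 trans-epoxy silyl ether
Product: 17 triethyl({(1R,2R,5S,8R)-1,5-dimethyl-8-[4-(trimethylsilyl)but-3-yn-1-yl]-6-oxabicyclo[3.2.1]octan-2-yl}oxy)silane, via ring-contracted aldehyde 15 (not isolated), via lactol 16 (not isolated)
Conditions: BF3·OEt2, CH2Cl2, −78 °C; then Et3SiH, −78 to −20 °C
Reagents that add atoms: none
Why: BF3 activates the oxirane, which opens at the tertiary C1 as the nearly antiperiplanar ring bond C7–C8 shifts from C7 to C1 (semipinacol rearrangement of a trans-2,3-epoxy silyl ether, the Suzuki–Tsuchihashi type known for ring contraction of cyclic trans-epoxy silyl ethers and acylates to β-oxy aldehydes); the seven-membered ring thereby becomes the cyclohexane and C7 is extruded as an O-silylated aldehyde. After silyl transfer to the C2 oxygen, aldehyde 15 is attacked by the C5 hydroxyl, now 1,3-diaxial to the formyl group (5-exo-trig hemiacetalisation to lactol 16), and BF3/Et3SiH reduces the derived cyclic oxocarbenium ion (ionic hydrogenation of a lactol) to the oxolane. Modes of closure: the cyclohexane is closed by the 1,2-shift itself (C1–C8 forms while C7–C8 breaks), the oxolane by 5-exo-trig C–O formation followed by hydride delivery to C7. Stereocontrol: C1 is set with inversion because C8 enters anti to the leaving oxirane oxygen, C2 keeps the oxirane oxygen and its configuration, C8 migrates with retention, C5 is untouched, and the bridge can only form cis across C1 and C5. The step needs C–C instead of hydride migration and opening at C1 instead of C2: the trans relation of OSiEt3 and oxirane holds H7 syn-clinal and the ring bond close to antiperiplanar to the breaking C1–O bond, and C1 is the tertiary oxirane carbon next to the oxygen-stabilised migration origin. The C5 hydroxyl lies syn to the oxirane and cannot open it from the back, and silyl loss instead of transfer only gives the free C2 alcohol, which converges in step 11.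

Step 11
Reactants: 17 triethyl({(1R,2R,5S,8R)-1,5-dimethyl-8-[4-(trimethylsilyl)but-3-yn-1-yl]-6-oxabicyclo[3.2.1]octan-2-yl}oxy)silane
Product: 18 (1R,2R,5S,8R)-8-(but-3-yn-1-yl)-1,5-dimethyl-6-oxabicyclo[3.2.1]octan-2-ol
Conditions: Bu4NF, THF, rt
Reagents that add atoms: none
Why: Fluoride cleaves both the hindered secondary triethylsilyl ether and the alkynyl C–Si bond, so that any material already desilylated at oxygen in step 10 converges here.

Step 12
Reactants: 18 (1R,2R,5S,8R)-8-(but-3-yn-1-yl)-1,5-dimethyl-6-oxabicyclo[3.2.1]octan-2-ol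
Product: 20 (1R,2R,5S,8R)-8-[(3E)-5-hydroxy-3-methylpent-3-en-1-yl]-1,5-dimethyl-6-oxabicyclo[3.2.1]octan-2-ol, via alkenylalane 19 (not isolated)
Conditions: Me3Al (5 equiv), Cp2ZrCl2, CH2Cl2, 0 °C to rt; then n-BuLi, (CH2O)n, THF, −78 °C to rt
Reagents that add atoms: trimethylaluminium C[Al](C)C; paraformaldehyde (as formaldehyde) C=O
Why: Negishi zirconium-catalysed syn-methylalumination of the terminal alkyne (the hydroxyl is carried as its aluminium alkoxide) followed by hydroxymethylation of the ate complex of 19 gives the (E)-trisubstituted allylic alcohol with retention of geometry.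

Step 13
Reactants: 20 (1R,2R,5S,8R)-8-[(3E)-5-hydroxy-3-methylpent-3-en-1-yl]-1,5-dimethyl-6-oxabicyclo[3.2.1]octan-2-ol; 21 umbelliferone (7-hydroxy-2H-chromen-2-one)
Product: 22 7-{[(2E)-5-[(1R,2R,5S,8R)-2-hydroxy-1,5-dimethyl-6-oxabicyclo[3.2.1]octan-8-yl]-3-methylpent-2-en-1-yl]oxy}-2H-chromen-2-one
Conditions: PPh3, diisopropyl azodicarboxylate, THF, 0 °C to rt
Reagents that add atoms: none
Why: Mitsunobu etherification: the acidic phenol displaces the activated primary allylic oxygen in an SN2 fashion, while the hindered secondary hydroxyl next to the quaternary C1 does not react and the coumarin lactone never meets a base or a strong nucleophile.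

## Compound list

1 | hex-1-en-5-yne | C=CCCC#C | starting material
2 | dimethyl[(1E)-2-methylhexa-1,5-dien-1-yl]alane | C[Al](C)/C=C(\C)CCC=C | intermediate
3 | (2E)-3-methylhepta-2,6-dien-1-ol | OC/C=C(\C)CCC=C | intermediate
4 | [(2S,3S)-3-(but-3-en-1-yl)-3-methyloxiran-2-yl]methanol | OC[C@@H]1O[C@@]1(C)CCC=C | intermediate
5 | (4-bromobut-1-yn-1-yl)trimethylsilane | C[Si](C)(C)C#CCCBr | starting material
6 | [4-(trimethylsilyl)but-3-yn-1-yl]magnesium bromide | C[Si](C)(C)C#CCC[Mg]Br | intermediate
7 | (2R,3S)-3-methyl-2-[4-(trimethylsilyl)but-3-yn-1-yl]hept-6-ene-1,3-diol | C=CCC[C@](C)(O)[C@@H](CO)CCC#C[Si](C)(C)C | intermediate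
8 | bis(trimethylsilyl) ether of 7, (2R,3S) | C=CCC[C@](C)(O[Si](C)(C)C)[C@@H](CO[Si](C)(C)C)CCC#C[Si](C)(C)C | intermediate
9 | (2S,3S)-3-methyl-2-[4-(trimethylsilyl)but-3-yn-1-yl]-3-[(trimethylsilyl)oxy]hept-6-enal | C=CCC[C@](C)(O[Si](C)(C)C)[C@@H](C=O)CCC#C[Si](C)(C)C | intermediate
10 | (3R,4R,5S)-2,5-dimethyl-4-[4-(trimethylsilyl)but-3-yn-1-yl]-5-[(trimethylsilyl)oxy]nona-1,8-dien-3-ol | C=CCC[C@](C)(O[Si](C)(C)C)[C@@H]([C@@H](O)C(C)=C)CCC#C[Si](C)(C)C | intermediate
11 | (3R,4R,5S)-2,5-dimethyl-4-[4-(trimethylsilyl)but-3-yn-1-yl]nona-1,8-diene-3,5-diol | C=CCC[C@](C)(O)[C@@H]([C@@H](O)C(C)=C)CCC#C[Si](C)(C)C | intermediate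
12 | (1S,2R,3R)-1,4-dimethyl-2-[4-(trimethylsilyl)but-3-yn-1-yl]cyclohept-4-ene-1,3-diol (secondary OH trans to the side chain and to the tertiary OH) | CC1=CCC[C@](C)(O)[C@H](CCC#C[Si](C)(C)C)[C@H]1O | intermediate
13 | (1S,2R,3R)-1,4-dimethyl-3-[(triethylsilyl)oxy]-2-[4-(trimethylsilyl)but-3-yn-1-yl]cyclohept-4-en-1-ol | CC1=CCC[C@](C)(O)[C@H](CCC#C[Si](C)(C)C)[C@H]1O[Si](CC)(CC)CC | intermediate
14 | trans-epoxy silyl ether: 4,5-epoxide of 13, oxirane oxygen cis to the tertiary OH and the side chain, trans to OSiEt3 | C[C@@]12O[C@@H]1CC[C@](C)(O)[C@H](CCC#C[Si](C)(C)C)[C@H]2O[Si](CC)(CC)CC | intermediate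
15 | 5-hydroxy-1,5-dimethyl-2-[(triethylsilyl)oxy]-6-[4-(trimethylsilyl)but-3-yn-1-yl]cyclohexane-1-carbaldehyde (CHO, OSiEt3, OH and side chain all cis) | O=C[C@]1(C)[C@H](O[Si](CC)(CC)CC)CC[C@](C)(O)[C@@H]1CCC#C[Si](C)(C)C | intermediate
16 | C7 lactol of 17: 1,5-dimethyl-2-[(triethylsilyl)oxy]-8-[4-(trimethylsilyl)but-3-yn-1-yl]-6-oxabicyclo[3.2.1]octan-7-ol (both C7 epimers) | C[Si](C)(C)C#CCC[C@@H]1[C@]2(C)C(O)O[C@@]1(C)CC[C@H]2O[Si](CC)(CC)CC | intermediate
17 | triethyl({(1R,2R,5S,8R)-1,5-dimethyl-8-[4-(trimethylsilyl)but-3-yn-1-yl]-6-oxabicyclo[3.2.1]octan-2-yl}oxy)silane | C[Si](C)(C)C#CCC[C@@H]1[C@]2(C)CO[C@@]1(C)CC[C@H]2O[Si](CC)(CC)CC | intermediate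
18 | (1R,2R,5S,8R)-8-(but-3-yn-1-yl)-1,5-dimethyl-6-oxabicyclo[3.2.1]octan-2-ol | C#CCC[C@@H]1[C@]2(C)CO[C@@]1(C)CC[C@H]2O | intermediate
19 | (E)-alkenyl(dimethyl)alane of 18, hydroxyl as its dimethylaluminium alkoxide | C[Al](C)/C=C(\C)CC[C@@H]1[C@]2(C)CO[C@@]1(C)CC[C@H]2O[Al](C)C | intermediate
20 | (1R,2R,5S,8R)-8-[(3E)-5-hydroxy-3-methylpent-3-en-1-yl]-1,5-dimethyl-6-oxabicyclo[3.2.1]octan-2-ol | C/C(=C\CO)CC[C@@H]1[C@]2(C)CO[C@@]1(C)CC[C@H]2O | intermediate
21 | umbelliferone (7-hydroxy-2H-chromen-2-one) | O=c1ccc2ccc(O)cc2o1 | starting material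
22 | 7-{[(2E)-5-[(1R,2R,5S,8R)-2-hydroxy-1,5-dimethyl-6-oxabicyclo[3.2.1]octan-8-yl]-3-methylpent-2-en-1-yl]oxy}-2H-chromen-2-one | C/C(=C\COc1ccc2ccc(=O)oc2c1)CC[C@@H]1[C@]2(C)CO[C@@]1(C)CC[C@H]2O | target

## Step count and risks

Total step count: 13. Longest linear sequence: 13 steps (1 to 22; 5 and 21 are commercial and enter in steps 3 and 13).

Steps most likely to fail:

Step 10. The cationic intermediate may be diverted: hydride shift from C7 would give the seven-membered β-silyloxy ketone, proton loss an allylic alcohol, fluoride capture a fluorohydrin; the aldehyde may also be reduced before it lactolises. The fallback is the stepwise acylate variant and sets out from 12. 4-Nitrobenzoyl chloride and pyridine acylate only the secondary hydroxyl and give the C7 4-nitrobenzoate F1. VO(acac)2 and t-BuOOH, as in step 9, give the trans-epoxy 4-nitrobenzoate F2. BF3·OEt2 at −78 °C effects the known ring contraction of trans-2,3-epoxy acylates, in which the cation at C7 is quenched by 1,3-acyl transfer to the C2 oxygen; the product is isolated as the lactol 4-nitrobenzoate F3. Et3SiH and BF3·OEt2 in a separate step give the bicyclic ether 4-nitrobenzoate F4. K2CO3 in MeOH removes the ester and the alkynyl silyl group, and the route is rejoined at 18.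

Step 9. Oxygen transfer may be slow or poorly face-selective, because delivery depends on a remote (bishomoallylic) tertiary hydroxyl. The fallback uses an allylic hydroxyl as anchor and sets out from 12. MnO2 oxidises the allylic alcohol to the cycloheptenone F5. NaBH4 with CeCl3·7H2O (Luche reduction) should deliver hydride anti to the adjacent side chain and give the C7-epimeric diol F6. VO(acac)2 and t-BuOOH, now directed by the allylic hydroxyl and by the C5 hydroxyl on the same face, give the all-cis epoxy diol F7. Mitsunobu inversion with 4-nitrobenzoic acid (PPh3, diisopropyl azodicarboxylate) gives the trans-epoxy 4-nitrobenzoate F2, which continues through the lactol 4-nitrobenzoate F3 and the bicyclic ether 4-nitrobenzoate F4 to 18.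

Step 12. Carbometalation may be incomplete or regio-unselective on a substrate that carries an aluminium alkoxide and a Lewis-basic bridged ether, and material may be lost by Lewis-acid opening of that ether. The fallback is the classical hydroalumination–iodination–cuprate sequence and sets out from 18. Excess n-BuLi, then (CH2O)n, gives the propargylic alcohol F8. NaAlH2(OCH2CH2OCH3)2, then I2, gives the (Z)-3-iodoallylic alcohol F9 by alkoxide-directed trans-hydroalumination. Me2CuLi replaces iodine by methyl with retention, and the route is rejoined at 20.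

Further compounds
F1 | step 10 | C7 4-nitrobenzoate of 12 (tertiary hydroxyl free) | CC1=CCC[C@](C)(O)[C@H](CCC#C[Si](C)(C)C)[C@H]1OC(=O)c1ccc(cc1)[N+](=O)[O-]
F2 | step 10 | trans-epoxy 4-nitrobenzoate (oxirane cis to the tertiary hydroxyl and side chain, trans to the ester) | C[C@@]12O[C@@H]1CC[C@](C)(O)[C@H](CCC#C[Si](C)(C)C)[C@H]2OC(=O)c1ccc(cc1)[N+](=O)[O-]
F3 | step 10 | lactol 4-nitrobenzoate: 7-hydroxy-1,5-dimethyl-8-[4-(trimethylsilyl)but-3-yn-1-yl]-6-oxabicyclo[3.2.1]octan-2-yl 4-nitrobenzoate | C[Si](C)(C)C#CCC[C@@H]1[C@]2(C)C(O)O[C@@]1(C)CC[C@H]2OC(=O)c1ccc(cc1)[N+](=O)[O-]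
F4 | step 10 | bicyclic ether 4-nitrobenzoate: (1R,2R,5S,8R)-1,5-dimethyl-8-[4-(trimethylsilyl)but-3-yn-1-yl]-6-oxabicyclo[3.2.1]octan-2-yl 4-nitrobenzoate | C[Si](C)(C)C#CCC[C@@H]1[C@]2(C)CO[C@@]1(C)CC[C@H]2OC(=O)c1ccc(cc1)[N+](=O)[O-]
F5 | step 9 | cycloheptenone: (6S,7S)-6-hydroxy-2,6-dimethyl-7-[4-(trimethylsilyl)but-3-yn-1-yl]cyclohept-2-en-1-one | CC1=CCC[C@](C)(O)[C@H](CCC#C[Si](C)(C)C)C1=O
F6 | step 9 | C7-epimeric diol: epimer of 12 at the secondary carbinol (both hydroxyls and the side chain cis) | CC1=CCC[C@](C)(O)[C@H](CCC#C[Si](C)(C)C)[C@@H]1O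
F7 | step 9 | all-cis epoxy diol (oxirane, both hydroxyls and side chain on one face) | C[C@@]12O[C@@H]1CC[C@](C)(O)[C@H](CCC#C[Si](C)(C)C)[C@@H]2O
F8 | step 12 | propargylic alcohol: (1R,2R,5S,8R)-8-(5-hydroxypent-3-yn-1-yl)-1,5-dimethyl-6-oxabicyclo[3.2.1]octan-2-ol | OCC#CCC[C@@H]1[C@]2(C)CO[C@@]1(C)CC[C@H]2O
F9 | step 12 | (Z)-3-iodoallylic alcohol: (1R,2R,5S,8R)-8-[(3Z)-5-hydroxy-3-iodopent-3-en-1-yl]-1,5-dimethyl-6-oxabicyclo[3.2.1]octan-2-ol | OC/C=C(\I)CC[C@@H]1[C@]2(C)CO[C@@]1(C)CC[C@H]2O
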